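Rate constants tell how fast a flask moves; how far this flask goes is reckoned here by counting turnovers.

in all of them: starting material 20 mM; free catalyst 0.98 mM

| run | coupling partner | temperature | remark | time |
|---|---|---|---|---|
| gamma | 12 mM | 25 °C | the very flask that is asked about, followed so far |  |
| epsilon | 12 mM | 20 °C | run made earlier |  |
| flask | 12.0 mM | 25 °C |  | 4.0 h |

| gamma: time / min | gamma: product / % | epsilon: time / min | epsilon: product / % |
|---|---|---|---|
| 15.0 | 13.7 | 15.0 | 7.3 |
| 50.0 | 41.0 | 50.0 | 27.0 |
| 80.0 | 55.3 | 80.0 | 40.1 |
| 150 | 59.6 | 150 | 58.8 |
| 180 | 59.4 | 180 | 59.5 |

(each reading ± 0.5 percentage points)

- south-west: at 4.0 h add free catalyst, 100 % of the amount charged, then wait 8.0 h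
- south-east: change nothing and wait 8.0 h more
- north: at 4.0 h raise the temperature by 15 K, then wait 8.0 h
- west: at 4.0 h add coupling partner, 50.0 % of the amount charged, then wait 8.0 h
- north-west: at 4.0 h take out 90 % of the product then present, then wait 8.0 h

- what is taken out of product is counted as made
- additions bring no volume worth counting

1. product, in percent of the starting material first charged, at 4.0 h
2. what to do for the largest gain in product; "none" if nothing gains more than 2 percentage points (south-west / south-east / north / west / north-west / none)
3. product present, with what was taken out counted in, in percent of the starting material first charged, after south-east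
4. product present, with what was taken out counted in, in percent of the starting material first charged, after north-west

Temperature clearly changes the speed, since at 50.0 min the gamma run reads 41.0 % and the colder epsilon run 27.0 %. The last readings, however, are 59.4 % and 59.5 %, which lie close together, so the charges are worth a look.

Suppose that one turnover, one pass of the catalyst round, uses one starting material and one coupling partner and releases one product. The turnover budget 12.2 is then the smaller charge divided by the catalyst charge: the passes each catalyst can make before the scarcer reagent is paid out. Here the coupling partner is the limiting reagent, at 12.0 mM against 20 mM. The budget times the catalyst charge, over the starting material charged, gives a ceiling of 60.0 %. This comes from the charges, and the last reading of the gamma run, which is a separate source, stands beside it.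

For the flask, this reckoning puts the product at that ceiling at 4.0 h. Waiting adds nothing to the budget. Adding 100 % of the free catalyst lowers the budget to 6.12 turnovers per catalyst but leaves the ceiling where it was. Adding 50.0 % of the coupling partner raises the budget to 18.4 and the ceiling to 90.0 %. That gain assumes the catalyst still turns after the stop, which readings taken after the stop do not show.

The forecast sits just below this ceiling, with 59.7 % now, 59.8 % after south-east and 59.9 % after north-west, and it chooses west, on the ground that “the stop is stoichiometric: the partner has run out”.

The flask gives 60.0 % now, 60.0 % after south-east and 60.0 % after north-west, and west gains 30 percentage points.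

    catalyst intermediate D → free catalyst + product (k = 78.0 /min, Ea = 81.0 kJ/mol)
    free catalyst → spent catalyst (k = 1.20 × 10⁻⁵ /min, Ea = 106 kJ/mol)
    coupling partner + catalyst intermediate B → catalyst intermediate C (k = 82.0 /M/min, Ea = 42.0 kJ/mol)
    starting material + free catalyst → catalyst intermediate A (k = 1800 /M/min, Ea = 36.0 kJ/mol)
    catalyst intermediate C ⇌ catalyst intermediate D (K = 1.10, k = 0.260 /min, Ea = 85.0 kJ/mol, ΔH = −41.0 kJ/mol)
    catalyst intermediate A → catalyst intermediate B (k = 22.0 /min, Ea = 63.0 kJ/mol)
    (constants at 25 °C)

At 240 min the flask, with its budget of 12.2 turnovers paid out, holds 0 % of its coupling partner. The neighbour flask, charged with 5.0 mM of starting material, has starting material as its smaller charge. Its budget is 5.10 turnovers, its ceiling 100 %, and 58.3 % of its coupling partner should remain. That neighbour gives 100 %, with 0 % of its starting material and 58 % of its coupling partner left.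

(The earlier runs and the new flask come from a simulation with constants of no real substance; noise was put on by code.)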